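**Plan**

Atom labels: tetrahydrofuran O–C1–C2–C3–C4(CH3); C5=C6 enol-lactone alkene; C7=C11 butenolide alkene; C8 acyloxy CH; C9 CH2; C10 C(CH3)OH; C12 lactone C=O; C13 CH2OAc.
Enabling feature: C4 is a methyl-bearing tertiary ether carbon of the tetrahydrofuran that carries the sp2 carbon C5, and the same ring oxygen sits on C1; this 2-methyl-2-vinyl-tetrahydrofuran pattern is the branched end of a geranyl-type allyl unit that the C1 hydroxyl reaches by 5-exo attack.
Cuts, in retrosynthetic order: the C8 ester and C13 acetate; C5=C6 and the butenolide (back to a fused furan); C5–C6 (closure of the ten-membered carbocycle); C8–C9 (furyl dithiane plus C9–C10 epoxide); O–C4 (the strategic cut).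
Forward: geranyl acetate gives the C1/C10-oxygenated chain; the tetrahydrofuran closes first (palladium); the furan is joined at C8–C9; the carbocycle closes at C5–C6 (Nozaki–Hiyama–Kishi); the furan becomes the alkylidene butenolide (singlet oxygen, dehydration); two acylations finish.
Stereochemistry: C10 and C1 from Katsuki–Sharpless epoxidation and invertive benzoate opening at C1; C4 from the chiral ligand on palladium; C8 from Noyori transfer hydrogenation; the epoxy ester from (R)-2-methylglycidol; the C5=C6 geometry is dictated by the ring.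

Key step: step 7

Assumption: the (R,R) antipode of the diphosphine is taken as the one that gives the required C4 configuration; the sense of induction for this trisubstituted allyl carbonate cannot be predicted with certainty, and the (S,S) ligand would replace it without other change if the opposite sense were found.

**Route**

Step 1
Reactants: 1 geranyl acetate
Product: 2 (2E,6E)-8-hydroxy-3,7-dimethylocta-2,6-dien-1-yl acetate
Conditions: SeO2 (cat.), t-BuOOH, salicylic acid (cat.), CH2Cl2, rt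
Reagents that add atoms: tert-butyl hydroperoxide CC(C)(C)OO (terminal oxidant; its oxygen reaches the product through SeO2, O=[Se]=O)
Why: Allylic oxidation with catalytic SeO2 (ene reaction, then 2,3-sigmatropic shift) should select the (E)-methyl group of the distal, more electron-rich trisubstituted alkene, the allylic acetate deactivating the proximal one.

Step 2
Reactants: 2 (2E,6E)-8-hydroxy-3,7-dimethylocta-2,6-dien-1-yl acetate
Product: 3 (2E)-5-[(2R,3R)-3-(hydroxymethyl)-3-methyloxiran-2-yl]-3-methylpent-2-en-1-yl acetate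
Conditions: Ti(OiPr)4 (10 mol %), diethyl D-(−)-tartrate (12 mol %), t-BuOOH, 4 Å molecular sieves, CH2Cl2, −20 °C
Reagents that add atoms: tert-butyl hydroperoxide CC(C)(C)OO
Why: Katsuki–Sharpless asymmetric epoxidation touches only the allylic-alcohol alkene, and the D-(−)-tartrate should deliver oxygen to the face that gives the (2R,3R)-epoxide, which fixes C10 (and C1 before its inversion).

Step 3
Reactants: 3 (2E)-5-[(2R,3R)-3-(hydroxymethyl)-3-methyloxiran-2-yl]-3-methylpent-2-en-1-yl acetate
Product: 4 (2E,6S,7R)-6-(benzoyloxy)-7,8-dihydroxy-3,7-dimethyloct-2-en-1-yl acetate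
Conditions: Ti(OiPr)4 (1.5 equiv), PhCO2H (1.5 equiv), CH2Cl2, rt
Reagents that add atoms: benzoic acid OC(=O)c1ccccc1
Why: Titanium-mediated opening of a 2,3-epoxy alcohol delivers the carboxylate to C3 of the epoxy alcohol (here C1, the less substituted carbon) by an SN2 path with inversion, so C1 becomes S while the tertiary C10–O bond stays intact.

Step 4
Reactants: 4 (2E,6S,7R)-6-(benzoyloxy)-7,8-dihydroxy-3,7-dimethyloct-2-en-1-yl acetate
Product: 5 (2E,6S)-6-(benzoyloxy)-3-methyl-6-[(4R)-2,2,4-trimethyl-1,3-dioxolan-4-yl]hex-2-en-1-yl acetate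
Conditions: 2,2-dimethoxypropane, PPTS (cat.), CH2Cl2, rt
Reagents that add atoms: 2,2-dimethoxypropane COC(C)(C)OC
Why: Acid-catalysed transketalisation forms the five-membered acetonide of the only free 1,2-diol (C9/C10), the C1 oxygen being blocked as its benzoate.

Step 5
Reactants: 5 (2E,6S)-6-(benzoyloxy)-3-methyl-6-[(4R)-2,2,4-trimethyl-1,3-dioxolan-4-yl]hex-2-en-1-yl acetate
Product: 6 (2E,6S)-3-methyl-6-[(4R)-2,2,4-trimethyl-1,3-dioxolan-4-yl]hex-2-ene-1,6-diol
Conditions: K2CO3 (cat.), MeOH, rt to 40 °C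
Reagents that add atoms: none
Why: Base-catalysed transesterification with methanol removes the acetate and the benzoate in one operation, and the acetonide is inert to base.

Step 6
Reactants: 6 (2E,6S)-3-methyl-6-[(4R)-2,2,4-trimethyl-1,3-dioxolan-4-yl]hex-2-ene-1,6-diol
Product: 7 (2E,6S)-6-hydroxy-3-methyl-6-[(4R)-2,2,4-trimethyl-1,3-dioxolan-4-yl]hex-2-en-1-yl methyl carbonate
Conditions: ClCO2Me (1.1 equiv), pyridine, CH2Cl2, −20 to 0 °C
Reagents that add atoms: methyl chloroformate COC(Cl)=O
Why: Acylation of the unhindered primary allylic hydroxyl should be much faster than that of the secondary C1 hydroxyl, which is flanked by the quaternary dioxolane carbon.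

Step 7
Reactants: 7 (2E,6S)-6-hydroxy-3-methyl-6-[(4R)-2,2,4-trimethyl-1,3-dioxolan-4-yl]hex-2-en-1-yl methyl carbonate
Product: 8 (4R)-4-[(2S,5R)-5-ethenyl-5-methyloxolan-2-yl]-2,2,4-trimethyl-1,3-dioxolane
Conditions: Pd2(dba)3·CHCl3 (2.5 mol %), (1R,2R)-N,N'-bis[2-(diphenylphosphino)benzoyl]cyclohexane-1,2-diamine (7.5 mol %), CH2Cl2, rt
Reagents that add atoms: none
Why: Zerovalent palladium ionises the primary allylic methyl carbonate with inversion to an allyl complex of divalent palladium spanning C4, C5 and the terminal CH2, and the methoxide released with CO2 deprotonates the C1 hydroxyl. The alkoxide then attacks C4 on the face away from the metal, a Tsuji–Trost allylic etherification whose closest known class is the palladium-catalysed asymmetric cyclisation of hydroxy allylic carbonates to 2-vinyl tetrahydrofurans and chromans with fully substituted ether carbons. The tetrahydrofuran closes in the 5-exo mode, since attack at the unsubstituted terminus would require a seven-membered ring and should not compete. The new stereocentre C4 is set by the chiral diphosphine, because the two faces of the allyl unit interconvert through the σ-bound form at the CH2 terminus faster than the ring closes, so the ligand pocket decides which diastereomeric complex cyclises. The step needs the face that places the vinyl group cis to the C1 side chain; the C1 centre exerts only a modest bias, so the ligand (available in both antipodes) should decide, and the acetonide leaves the C1 hydroxyl as the only nucleophile.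

Step 8
Reactants: 8 (4R)-4-[(2S,5R)-5-ethenyl-5-methyloxolan-2-yl]-2,2,4-trimethyl-1,3-dioxolane
Product: 9 (2R)-2-[(2S,5R)-5-ethenyl-5-methyloxolan-2-yl]propane-1,2-diol
Conditions: AcOH/H2O/THF (3:1:1), 40 °C
Reagents that add atoms: none
Why: Mild aqueous acid hydrolyses the dioxolane, and the tertiary allylic ether is not expected to ionise under these conditions.

Step 9
Reactants: 9 (2R)-2-[(2S,5R)-5-ethenyl-5-methyloxolan-2-yl]propane-1,2-diol
Product: 11 (2R,5S)-2-ethenyl-2-methyl-5-[(2R)-2-methyloxiran-2-yl]oxolane, via primary tosylate 10 (not isolated)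
Conditions: NaH (2.5 equiv), N-tosylimidazole (1.05 equiv), THF, 0 °C to rt
Reagents that add atoms: none
Why: The primary alkoxide is sulfonylated selectively and the tertiary alkoxide displaces the tosylate in a 3-exo-tet Williamson closure, so no bond to C10 breaks and its configuration is kept.

Step 10
Reactants: 12 furan-3,4-diyldimethanol
Product: 13 [4-({[tert-butyl(diphenyl)silyl]oxy}methyl)furan-3-yl]methanol
Conditions: TBDPSCl (1.0 equiv), imidazole, DMF, 0 °C; 12 in excess (3 equiv), recovered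
Reagents that add atoms: tert-butyl(chloro)diphenylsilane CC(C)(C)[Si](Cl)(c1ccccc1)c1ccccc1
Why: Monosilylation of a symmetrical diol, for which the excess of diol and the bulky silyl chloride should favour the mono-ether.

Step 11
Reactants: 13 [4-({[tert-butyl(diphenyl)silyl]oxy}methyl)furan-3-yl]methanol
Product: 14 4-({[tert-butyl(diphenyl)silyl]oxy}methyl)furan-3-carbaldehyde
Conditions: MnO2 (excess), CH2Cl2, rt
Reagents that add atoms: none
Why: MnO2 oxidises the heteroaryl carbinol (a benzylic-type alcohol) to the aldehyde without touching the furan or the silyl ether.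

Step 12
Reactants: 14 4-({[tert-butyl(diphenyl)silyl]oxy}methyl)furan-3-carbaldehyde
Product: 15 2-[4-({[tert-butyl(diphenyl)silyl]oxy}methyl)furan-3-yl]-1,3-dithiane
Conditions: HS(CH2)3SH, BF3·OEt2 (cat.), CH2Cl2, −20 to 0 °C
Reagents that add atoms: propane-1,3-dithiol SCCCS
Why: Lewis acid-catalysed dithioacetalisation turns the aldehyde carbon (the future C8) into an acyl anion equivalent (umpolung).

Step 13
Reactants: 15 2-[4-({[tert-butyl(diphenyl)silyl]oxy}methyl)furan-3-yl]-1,3-dithiane; 11 (2R,5S)-2-ethenyl-2-methyl-5-[(2R)-2-methyloxiran-2-yl]oxolane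
Product: 17 (2R)-1-{2-[4-({[tert-butyl(diphenyl)silyl]oxy}methyl)furan-3-yl]-1,3-dithian-2-yl}-2-[(2S,5R)-5-ethenyl-5-methyloxolan-2-yl]propan-2-ol, via lithiated dithiane 16 (not isolated)
Conditions: 15, n-BuLi, THF, −78 to −20 °C; then 11, DMPU, −20 to 0 °C
Reagents that add atoms: none
Why: Corey–Seebach alkylation, in which the 2-aryl-2-lithio-1,3-dithiane opens the terminal epoxide at its CH2 carbon (C9) by SN2 attack, forming C8–C9 and releasing the C10 tertiary alcohol with its configuration unchanged.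

Step 14
Reactants: 17 (2R)-1-{2-[4-({[tert-butyl(diphenyl)silyl]oxy}methyl)furan-3-yl]-1,3-dithian-2-yl}-2-[(2S,5R)-5-ethenyl-5-methyloxolan-2-yl]propan-2-ol
Product: 18 (3R)-1-[4-({[tert-butyl(diphenyl)silyl]oxy}methyl)furan-3-yl]-3-[(2S,5R)-5-ethenyl-5-methyloxolan-2-yl]-3-hydroxybutan-1-one
Conditions: MeI, CaCO3, MeCN/H2O (9:1), 45 °C
Reagents that add atoms: water O
Why: S-Methylation turns the dithiane into a leaving group and water hydrolyses it to the ketone under nearly neutral, CaCO3-buffered conditions that should spare the furan, the silyl ether and the retro-aldol-prone β-hydroxy ketone.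

Step 15
Reactants: 18 (3R)-1-[4-({[tert-butyl(diphenyl)silyl]oxy}methyl)furan-3-yl]-3-[(2S,5R)-5-ethenyl-5-methyloxolan-2-yl]-3-hydroxybutan-1-one
Product: 19 (1S,3R)-1-[4-({[tert-butyl(diphenyl)silyl]oxy}methyl)furan-3-yl]-3-[(2S,5R)-5-ethenyl-5-methyloxolan-2-yl]butane-1,3-diol
Conditions: RuCl[(S,S)-TsDPEN](p-cymene) (2 mol %), HCO2H/Et3N (5:2), CH2Cl2, rt
Reagents that add atoms: none
Why: Noyori asymmetric transfer hydrogenation of a heteroaryl alkyl ketone, in which the (S,S)-catalyst should deliver hydride to the face that gives the (S)-carbinol at C8 under catalyst control, independent of C10 and without reducing the vinyl group.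

Step 16
Reactants: 19 (1S,3R)-1-[4-({[tert-butyl(diphenyl)silyl]oxy}methyl)furan-3-yl]-3-[(2S,5R)-5-ethenyl-5-methyloxolan-2-yl]butane-1,3-diol
Product: 21 (1S,3R)-1-[4-({[tert-butyl(diphenyl)silyl]oxy}methyl)-2-iodofuran-3-yl]-3-[(2S,5R)-5-ethenyl-5-methyloxolan-2-yl]butane-1,3-diol, via trilithio species 20 (not isolated)
Conditions: n-BuLi (3.3 equiv), TMEDA, THF, −78 to 0 °C; then I2, −78 °C
Reagents that add atoms: iodine II
Why: Alkoxide-directed ortho-lithiation, in which the lithium alkoxide at C8 guides the base to the adjacent furan α-position C6 and not to C12 beside the bulky, weakly coordinating silyloxymethyl group, and iodine traps the furyllithium.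

Step 17
Reactants: 21 (1S,3R)-1-[4-({[tert-butyl(diphenyl)silyl]oxy}methyl)-2-iodofuran-3-yl]-3-[(2S,5R)-5-ethenyl-5-methyloxolan-2-yl]butane-1,3-diol
Product: 22 (4S,6R)-2,2-di-tert-butyl-4-[4-({[tert-butyl(diphenyl)silyl]oxy}methyl)-2-iodofuran-3-yl]-6-[(2S,5R)-5-ethenyl-5-methyloxolan-2-yl]-6-methyl-1,3,2-dioxasilinane
Conditions: t-Bu2Si(OTf)2, 2,6-lutidine, CH2Cl2, 0 °C to rt
Reagents that add atoms: di-tert-butylsilyl bis(trifluoromethanesulfonate) CC(C)(C)[Si](OS(=O)(=O)C(F)(F)F)(OS(=O)(=O)C(F)(F)F)C(C)(C)C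
Why: The bis-triflate silylates the 1,3-diol, tertiary hydroxyl included, as a six-membered silylene that masks the C8 and C10 oxygens for the ring closure and the later oxidation chemistry.

Step 18
Reactants: 22 (4S,6R)-2,2-di-tert-butyl-4-[4-({[tert-butyl(diphenyl)silyl]oxy}methyl)-2-iodofuran-3-yl]-6-[(2S,5R)-5-ethenyl-5-methyloxolan-2-yl]-6-methyl-1,3,2-dioxasilinane
Product: 24 (2R,5S)-5-[(4R,6S)-2,2-di-tert-butyl-6-[4-({[tert-butyl(diphenyl)silyl]oxy}methyl)-2-iodofuran-3-yl]-4-methyl-1,3,2-dioxasilinan-4-yl]-2-methyloxolane-2-carbaldehyde, via vicinal diol 23 (not isolated)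
Conditions: OsO4 (2 mol %), NaIO4 (4 equiv), 2,6-lutidine, dioxane/H2O (3:1), rt
Reagents that add atoms: OsO4 O=[Os](=O)(=O)=O (delivers the aldehyde oxygen and is re-formed by sodium periodate [Na+].[O-]I(=O)(=O)=O)
Why: Lemieux–Johnson cleavage, in which OsO4 dihydroxylates the isolated vinyl group faster than the iodofuran (ozone would attack the furan) and periodate cleaves the diol to the non-enolisable C5 aldehyde.

Step 19
Reactants: 24 (2R,5S)-5-[(4R,6S)-2,2-di-tert-butyl-6-[4-({[tert-butyl(diphenyl)silyl]oxy}methyl)-2-iodofuran-3-yl]-4-methyl-1,3,2-dioxasilinan-4-yl]-2-methyloxolane-2-carbaldehyde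
Product: 25 macrocyclic furyl carbinol (C5–C6 bond closed; C5–OH as a mixture of epimers; furan across C6/C7/C11/C12; C8,C10-O-silylene; C13-OTBDPS)
Conditions: CrCl2 (10 equiv), NiCl2 (10 mol %), DMSO, rt, high dilution (slow addition of 24)
Reagents that add atoms: none
Why: Intramolecular Nozaki–Hiyama–Kishi reaction, in which nickel-catalysed activation of the C6–I bond, transmetalation to chromium and addition of the furylchromium species to the C5 aldehyde close the ten-membered carbocycle (a nine-membered oxa-bridged ring), a closure known for halofuran aldehydes and helped here by the cis-tetrahydrofuran and the silylene, which hold the two ends together; the C5 configuration does not matter.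

Step 20
Reactants: 25 macrocyclic furyl carbinol
Product: 27 C5 O-(S-methyl dithiocarbonate) of 25, via sodium xanthate 26 (not isolated)
Conditions: NaH, THF, 0 °C; CS2; then MeI, rt
Reagents that add atoms: carbon disulfide S=C=S; iodomethane CI
Why: Xanthate formation from the alkoxide, CS2 and MeI prepares the hindered furyl carbinol for radical deoxygenation.

Step 21
Reactants: 27 C5 O-(S-methyl dithiocarbonate) of 25
Product: 28 C5-methylene macrocyclic furan (C8,C10-O-silylene; C13-OTBDPS)
Conditions: Bu3SnH, AIBN (cat.), toluene, 90 °C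
Reagents that add atoms: none
Why: Barton–McCombie deoxygenation proceeds through the furan-stabilised C5 radical, which takes hydrogen from the stannane, and the radical path avoids a C5 cation that could trigger a 1,2-shift toward the ring oxygen.

Step 22
Reactants: 28 C5-methylene macrocyclic furan
Product: 30 C6-hydroxy butenolide (hemiketal at C6; C12 lactone carbonyl; C7=C11), via furan endoperoxide 29 (not isolated)
Conditions: O2, visible light, 5,10,15,20-tetraphenylporphyrin (cat.), i-Pr2NEt, CH2Cl2, −78 °C to rt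
Reagents that add atoms: oxygen O=O
Why: Singlet oxygen adds across the furan in a [4+2] cycloaddition and the amine removes the only bridgehead hydrogen (C12–H) in a Kornblum–DeLaMare fragmentation, so the carbonyl forms at C12 and the hemiketal hydroxyl at C6 regiospecifically.

Step 23
Reactants: 30 C6-hydroxy butenolide
Product: 32 protected dienolide (C5=C6 and C7=C11; C8,C10-O-silylene; C13-OTBDPS), via hemiketal mesylate 31 (not isolated)
Conditions: MsCl, Et3N, DMAP (cat.), CH2Cl2, 0 °C to rt
Reagents that add atoms: none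
Why: Activation of the hemiketal hydroxyl and base-mediated elimination toward C5, the only neighbour bearing hydrogen, is the standard dehydration of 5-alkyl-5-hydroxybutenolides to γ-alkylidene butenolides, and the ring forces C4 and C7 cis on the new C5=C6 bond.

Step 24
Reactants: 32 protected dienolide
Product: 33 dienolide triol (C8–OH, C10–OH, C13–OH)
Conditions: HF·pyridine, pyridine, THF, 0 °C to rt
Reagents that add atoms: none
Why: Fluoride-mediated cleavage removes the silyl ether and the silylene under buffered conditions that the dienolide should tolerate.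

Step 25
Reactants: 33 dienolide triol
Product: 34 C13 monoacetate of 33
Conditions: AcCl (1.1 equiv), 2,4,6-collidine, CH2Cl2, −78 °C
Reagents that add atoms: acetyl chloride CC(Cl)=O
Why: Kinetic acylation at low temperature with a hindered base should select the primary allylic hydroxyl over the hindered secondary C8 and the tertiary C10 hydroxyl.

Step 26
Reactants: 35 (R)-2-methylglycidol
Product: 36 (S)-2-methyloxirane-2-carboxylic acid
Conditions: RuCl3·xH2O (2 mol %), NaIO4, EtOAc/MeCN/H2O, 0 °C to rt; used directly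
Reagents that add atoms: sodium periodate [Na+].[O-]I(=O)(=O)=O (terminal oxidant; oxygen transferred through RuO4)
Why: RuO4 generated in situ oxidises the primary alcohol to the acid without opening the epoxide, and the quaternary stereocentre cannot epimerise (the descriptor changes from R to S only through the priority rules).

Step 27
Reactants: 36 (S)-2-methyloxirane-2-carboxylic acid; 34 C13 monoacetate of 33
Product: 38 CNP0142137.1, via mixed anhydride 37 (not isolated)
Conditions: 36, 2,4,6-trichlorobenzoyl chloride, Et3N, THF, 0 °C; then 34, DMAP, toluene, rt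
Reagents that add atoms: none
Why: Yamaguchi esterification through the mixed anhydride acylates the secondary C8 hydroxyl while the tertiary C10 hydroxyl stays inert, and the quaternary α-carbon of the acid cannot racemise.

**Compound list**

1 | geranyl acetate | CC(=O)OC/C=C(\C)CCC=C(C)C | starting material
2 | (2E,6E)-8-hydroxy-3,7-dimethylocta-2,6-dien-1-yl acetate | CC(=O)OC/C=C(\C)CC/C=C(\C)CO | intermediate
3 | (2E)-5-[(2R,3R)-3-(hydroxymethyl)-3-methyloxiran-2-yl]-3-methylpent-2-en-1-yl acetate | CC(=O)OC/C=C(\C)CC[C@H]1O[C@]1(C)CO | intermediate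
4 | (2E,6S,7R)-6-(benzoyloxy)-7,8-dihydroxy-3,7-dimethyloct-2-en-1-yl acetate | CC(=O)OC/C=C(\C)CC[C@H](OC(=O)c1ccccc1)[C@](C)(O)CO | intermediate
5 | (2E,6S)-6-(benzoyloxy)-3-methyl-6-[(4R)-2,2,4-trimethyl-1,3-dioxolan-4-yl]hex-2-en-1-yl acetate | CC(=O)OC/C=C(\C)CC[C@H](OC(=O)c1ccccc1)[C@@]1(C)COC(C)(C)O1 | intermediate
6 | (2E,6S)-3-methyl-6-[(4R)-2,2,4-trimethyl-1,3-dioxolan-4-yl]hex-2-ene-1,6-diol | OC/C=C(\C)CC[C@H](O)[C@@]1(C)COC(C)(C)O1 | intermediate
7 | (2E,6S)-6-hydroxy-3-methyl-6-[(4R)-2,2,4-trimethyl-1,3-dioxolan-4-yl]hex-2-en-1-yl methyl carbonate | COC(=O)OC/C=C(\C)CC[C@H](O)[C@@]1(C)COC(C)(C)O1 | intermediate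
8 | (4R)-4-[(2S,5R)-5-ethenyl-5-methyloxolan-2-yl]-2,2,4-trimethyl-1,3-dioxolane (vinyl cis to the dioxolanyl group) | C=C[C@@]1(C)CC[C@H](O1)[C@@]2(C)COC(C)(C)O2 | intermediate
9 | (2R)-2-[(2S,5R)-5-ethenyl-5-methyloxolan-2-yl]propane-1,2-diol | C=C[C@@]1(C)CC[C@H](O1)[C@](C)(O)CO | intermediate
10 | (2R)-2-[(2S,5R)-5-ethenyl-5-methyloxolan-2-yl]-2-hydroxypropyl 4-methylbenzenesulfonate (not isolated) | C=C[C@@]1(C)CC[C@H](O1)[C@](C)(O)COS(=O)(=O)c2ccc(C)cc2 | intermediate
11 | (2R,5S)-2-ethenyl-2-methyl-5-[(2R)-2-methyloxiran-2-yl]oxolane | C=C[C@@]1(C)CC[C@H](O1)[C@@]2(C)CO2 | intermediate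
12 | furan-3,4-diyldimethanol | OCc1cocc1CO | starting material
13 | [4-({[tert-butyl(diphenyl)silyl]oxy}methyl)furan-3-yl]methanol | OCc1cocc1CO[Si](c2ccccc2)(c3ccccc3)C(C)(C)C | intermediate
14 | 4-({[tert-butyl(diphenyl)silyl]oxy}methyl)furan-3-carbaldehyde | O=Cc1cocc1CO[Si](c2ccccc2)(c3ccccc3)C(C)(C)C | intermediate
15 | 2-[4-({[tert-butyl(diphenyl)silyl]oxy}methyl)furan-3-yl]-1,3-dithiane | C1CSC(SC1)c2cocc2CO[Si](c3ccccc3)(c4ccccc4)C(C)(C)C | intermediate
16 | 2-lithio derivative of dithiane 15 (not isolated) | [Li]C1(SCCCS1)c2cocc2CO[Si](c3ccccc3)(c4ccccc4)C(C)(C)C | intermediate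
17 | (2R)-1-{2-[4-({[tert-butyl(diphenyl)silyl]oxy}methyl)furan-3-yl]-1,3-dithian-2-yl}-2-[(2S,5R)-5-ethenyl-5-methyloxolan-2-yl]propan-2-ol | C=C[C@@]1(C)CC[C@H](O1)[C@](C)(O)CC2(SCCCS2)c3cocc3CO[Si](c4ccccc4)(c5ccccc5)C(C)(C)C | intermediate
18 | (3R)-1-[4-({[tert-butyl(diphenyl)silyl]oxy}methyl)furan-3-yl]-3-[(2S,5R)-5-ethenyl-5-methyloxolan-2-yl]-3-hydroxybutan-1-one | C=C[C@@]1(C)CC[C@H](O1)[C@](C)(O)CC(=O)c2cocc2CO[Si](c3ccccc3)(c4ccccc4)C(C)(C)C | intermediate
19 | (1S,3R)-1-[4-({[tert-butyl(diphenyl)silyl]oxy}methyl)furan-3-yl]-3-[(2S,5R)-5-ethenyl-5-methyloxolan-2-yl]butane-1,3-diol | C=C[C@@]1(C)CC[C@H](O1)[C@](C)(O)C[C@H](O)c2cocc2CO[Si](c3ccccc3)(c4ccccc4)C(C)(C)C | intermediate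
20 | trilithio species of 19: C8 and C10 lithium alkoxides, lithium at furan C6 (not isolated) | C=C[C@@]1(C)CC[C@H](O1)[C@](C)(O[Li])C[C@H](O[Li])c2c([Li])occ2CO[Si](c3ccccc3)(c4ccccc4)C(C)(C)C | intermediate
21 | (1S,3R)-1-[4-({[tert-butyl(diphenyl)silyl]oxy}methyl)-2-iodofuran-3-yl]-3-[(2S,5R)-5-ethenyl-5-methyloxolan-2-yl]butane-1,3-diol | C=C[C@@]1(C)CC[C@H](O1)[C@](C)(O)C[C@H](O)c2c(I)occ2CO[Si](c3ccccc3)(c4ccccc4)C(C)(C)C | intermediate
22 | (4S,6R)-2,2-di-tert-butyl-4-[4-({[tert-butyl(diphenyl)silyl]oxy}methyl)-2-iodofuran-3-yl]-6-[(2S,5R)-5-ethenyl-5-methyloxolan-2-yl]-6-methyl-1,3,2-dioxasilinane | C=C[C@@]1(C)CC[C@H](O1)[C@@]2(C)C[C@@H](c3c(I)occ3CO[Si](c4ccccc4)(c5ccccc5)C(C)(C)C)O[Si](C(C)(C)C)(C(C)(C)C)O2 | intermediate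
23 | 1,2-diol from dihydroxylation of the vinyl group of 22 (C5 epimers; not isolated) | OCC(O)[C@@]1(C)CC[C@H](O1)[C@@]2(C)C[C@@H](c3c(I)occ3CO[Si](c4ccccc4)(c5ccccc5)C(C)(C)C)O[Si](C(C)(C)C)(C(C)(C)C)O2 | intermediate
24 | (2R,5S)-5-[(4R,6S)-2,2-di-tert-butyl-6-[4-({[tert-butyl(diphenyl)silyl]oxy}methyl)-2-iodofuran-3-yl]-4-methyl-1,3,2-dioxasilinan-4-yl]-2-methyloxolane-2-carbaldehyde | O=C[C@@]1(C)CC[C@H](O1)[C@@]2(C)C[C@@H](c3c(I)occ3CO[Si](c4ccccc4)(c5ccccc5)C(C)(C)C)O[Si](C(C)(C)C)(C(C)(C)C)O2 | intermediate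
25 | macrocyclic furyl carbinol: ten-membered carbocycle closed at C5–C6, C5–OH (epimers), furan across C6/C7/C11/C12, C8,C10-O-di-tert-butylsilylene, C13-OTBDPS | OC1[C@@]2(C)CC[C@H](O2)[C@@]3(C)C[C@H](O[Si](C(C)(C)C)(C(C)(C)C)O3)c4c1occ4CO[Si](c5ccccc5)(c6ccccc6)C(C)(C)C | intermediate
26 | sodium C5 xanthate of 25 (not isolated) | [Na+].[S-]C(=S)OC1[C@@]2(C)CC[C@H](O2)[C@@]3(C)C[C@H](O[Si](C(C)(C)C)(C(C)(C)C)O3)c4c1occ4CO[Si](c5ccccc5)(c6ccccc6)C(C)(C)C | intermediate
27 | C5 O-(S-methyl dithiocarbonate) of 25 | CSC(=S)OC1[C@@]2(C)CC[C@H](O2)[C@@]3(C)C[C@H](O[Si](C(C)(C)C)(C(C)(C)C)O3)c4c1occ4CO[Si](c5ccccc5)(c6ccccc6)C(C)(C)C | intermediate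
28 | C5-methylene macrocyclic furan (C8,C10-O-silylene, C13-OTBDPS) | C1[C@@]2(C)CC[C@H](O2)[C@@]3(C)C[C@H](O[Si](C(C)(C)C)(C(C)(C)C)O3)c4c1occ4CO[Si](c5ccccc5)(c6ccccc6)C(C)(C)C | intermediate
29 | furan endoperoxide of 28: O–O bridge between C6 and C12 (not isolated) | C1[C@@]2(C)CC[C@H](O2)[C@@]3(C)C[C@H](O[Si](C(C)(C)C)(C(C)(C)C)O3)C4=C(CO[Si](c5ccccc5)(c6ccccc6)C(C)(C)C)C7OOC14O7 | intermediate
30 | C6-hydroxy butenolide: hemiketal OH at C6 (epimers), C12 lactone C=O, C7=C11 | C1[C@@]2(C)CC[C@H](O2)[C@@]3(C)C[C@H](O[Si](C(C)(C)C)(C(C)(C)C)O3)C4=C(CO[Si](c5ccccc5)(c6ccccc6)C(C)(C)C)C(=O)OC14O | intermediate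
31 | C6 methanesulfonate of 30 (not isolated) | C1[C@@]2(C)CC[C@H](O2)[C@@]3(C)C[C@H](O[Si](C(C)(C)C)(C(C)(C)C)O3)C4=C(CO[Si](c5ccccc5)(c6ccccc6)C(C)(C)C)C(=O)OC14OS(C)(=O)=O | intermediate
32 | protected dienolide: C5=C6 (E) and C7=C11, C8,C10-O-di-tert-butylsilylene, C13-OTBDPS | CC(C)(C)[Si](c5ccccc5)(c6ccccc6)OCC1=C2/C(=C\[C@@]3(C)CC[C@H](O3)[C@@]4(C)C[C@@H]2O[Si](C(C)(C)C)(C(C)(C)C)O4)OC1=O | intermediate
33 | dienolide triol (8S-OH, 10R-OH, C13-OH) | OCC1=C2/C(=C\[C@@]3(C)CC[C@H](O3)[C@](C)(O)C[C@@H]2O)OC1=O | intermediate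
34 | C13 monoacetate of 33 | CC(=O)OCC1=C2/C(=C\[C@@]3(C)CC[C@H](O3)[C@](C)(O)C[C@@H]2O)OC1=O | intermediate
35 | (R)-2-methylglycidol [(2R)-(2-methyloxiran-2-yl)methanol] | OC[C@]1(C)CO1 | starting material
36 | (S)-2-methyloxirane-2-carboxylic acid | OC(=O)[C@]1(C)CO1 | intermediate
37 | (S)-2-methyloxirane-2-carboxylic 2,4,6-trichlorobenzoic anhydride (not isolated) | O=C(OC(=O)[C@]1(C)CO1)c2c(Cl)cc(Cl)cc2Cl | intermediate
38 | CNP0142137.1 | CC(=O)OCC1=C2/C(=C\[C@@]3(C)CC[C@H](O3)[C@](C)(O)C[C@@H]2OC(=O)[C@]2(C)CO2)OC1=O | target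

**Step count and risks**

Total steps: 27. Longest linear sequence: 23 steps (steps 1–9, 13–25 and 27).

Steps most likely to fail:

1. Step 19 (ring closure at C5–C6). Intermolecular coupling to oligomers, or protonation of the furylchromium species before it reaches the hindered aldehyde, may outrun the medium-ring closure. Fallback: set out from diol 19, before any iodination. Silylation as in step 17 gives the des-iodo silylene F1, and Lemieux–Johnson cleavage as in step 18 gives the des-iodo aldehyde F2. A Lewis acid (Sc(OTf)3, or BF3·OEt2 at low temperature) in dilute CH2Cl2 then closes the ring by intramolecular Friedel–Crafts hydroxyalkylation at the furan C6–H; the other α-position C12 cannot reach the aldehyde. This gives carbinol 25, where the route resumes at step 20. The fallback also removes the need for the regioselective metalation of step 16.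

2. Step 7 (allylic etherification at C4). Facial discrimination at C4 may be insufficient if the bias of the C1 centre opposes the ligand, and the allyl complex may be lost by β-hydride elimination to a diene. Fallback: set out from diol 6 and form the same O–C4 bond by stereospecific substitution. Katsuki–Sharpless epoxidation of the allylic alcohol with diethyl L-(+)-tartrate gives the (2S,3S)-epoxy alcohol F3. Camphorsulfonic acid in CH2Cl2 then induces 5-exo opening at the tertiary carbon C4 by the C1 hydroxyl with inversion, giving the tetrahydrofuran diol F4 with C4 as required. Garegg–Samuelsson deoxygenation of the terminal 1,2-diol (PPh3, I2, imidazole, toluene, reflux) gives vinyl tetrahydrofuran 8, where the route resumes at step 8.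

3. Step 3 (benzoate opening at C1). Attack of benzoate at the tertiary carbon C10 may compete, and the C1 benzoate may migrate to C9 before the acetonide is in place. Fallback: set out from allylic alcohol 2 and invert C10 in place of C1. Epoxidation with diethyl L-(+)-tartrate gives the enantiomeric epoxy alcohol F5. Dilute HClO4 in THF/H2O opens it with water at the tertiary carbon C10 with inversion, giving the triol F6 with C1 and C10 as required. 2,2-Dimethoxypropane and PPTS under equilibrating conditions give the less substituted terminal acetonide, the hydroxy acetonide F7, and K2CO3 in MeOH removes the acetate to give diol 6, where the route resumes at step 6.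

Further compounds
F1 | step 19 | (4S,6R)-2,2-di-tert-butyl-4-[4-({[tert-butyl(diphenyl)silyl]oxy}methyl)furan-3-yl]-6-[(2S,5R)-5-ethenyl-5-methyloxolan-2-yl]-6-methyl-1,3,2-dioxasilinane | C=C[C@@]1(C)CC[C@H](O1)[C@@]2(C)C[C@@H](c3cocc3CO[Si](c4ccccc4)(c5ccccc5)C(C)(C)C)O[Si](C(C)(C)C)(C(C)(C)C)O2
F2 | step 19 | (2R,5S)-5-[(4R,6S)-2,2-di-tert-butyl-6-[4-({[tert-butyl(diphenyl)silyl]oxy}methyl)furan-3-yl]-4-methyl-1,3,2-dioxasilinan-4-yl]-2-methyloxolane-2-carbaldehyde | O=C[C@@]1(C)CC[C@H](O1)[C@@]2(C)C[C@@H](c3cocc3CO[Si](c4ccccc4)(c5ccccc5)C(C)(C)C)O[Si](C(C)(C)C)(C(C)(C)C)O2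
F3 | step 7 | {(2S,3S)-3-[(3S)-3-hydroxy-3-[(4R)-2,2,4-trimethyl-1,3-dioxolan-4-yl]propyl]-3-methyloxiran-2-yl}methanol | OC[C@@H]1O[C@@]1(C)CC[C@H](O)[C@@]2(C)COC(C)(C)O2
F4 | step 7 | (1S)-1-[(2R,5S)-2-methyl-5-[(4R)-2,2,4-trimethyl-1,3-dioxolan-4-yl]oxolan-2-yl]ethane-1,2-diol | OC[C@H](O)[C@@]1(C)CC[C@H](O1)[C@@]2(C)COC(C)(C)O2
F5 | step 3 | (2E)-5-[(2S,3S)-3-(hydroxymethyl)-3-methyloxiran-2-yl]-3-methylpent-2-en-1-yl acetate | CC(=O)OC/C=C(\C)CC[C@@H]1O[C@@]1(C)CO
F6 | step 3 | (2E,6S,7R)-6,7,8-trihydroxy-3,7-dimethyloct-2-en-1-yl acetate | CC(=O)OC/C=C(\C)CC[C@H](O)[C@](C)(O)CO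
F7 | step 3 | (2E,6S)-6-hydroxy-3-methyl-6-[(4R)-2,2,4-trimethyl-1,3-dioxolan-4-yl]hex-2-en-1-yl acetate | CC(=O)OC/C=C(\C)CC[C@H](O)[C@@]1(C)COC(C)(C)O1
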